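# Gardenin D by photochemical acylation of a trimethoxybenzoquinone: synthesis design

## The problem

Gardenin D (17) is a flavone whose ring A has no free position: C5 carries a hydroxyl, C6, C7 and C8 carry methoxyls, C8a carries the ring oxygen O1 and C4a the carbonyl carbon C4, while ring B has a 3'-hydroxyl beside a 4'-methoxyl. There is no stereocentre, so the task is purely one of regiochemistry: five contiguous oxygens on ring A with exactly one left unmethylated, and one of two ring B oxygens left free. Ring C is fused to ring A through C4a and C8a, so C4 must be joined to C4a, and O1 to C2, on an extremely electron-rich arene. Pentaoxygenated benzenes and the related hydroquinones are oxidised by air and by most electrophiles, and strong Lewis acids strip their methyl ethers, so an ionic acylation at C4a works at the edge of what the substrate tolerates. The opening is that the oxygens on C6 and C8a are para to each other. Ring A can therefore be written at the quinone level as 2,3,5-trimethoxy-1,4-benzoquinone (6), whose only hydrogen-bearing carbon is C4a, and the C4–C4a bond becomes the union of that carbon with a formyl carbon through an acyl radical. This union returns ring A to the hydroquinone level with two hydroxyls that differ by chelation: the one beside the new ketone becomes O1, the other becomes the C6 methoxyl. The C5 methoxyl is the only one peri to the C4 carbonyl, which lets it be removed selectively at the end together with a ring B protecting group.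

## Retrosynthesis

**17 from 15.** Only two oxygen–carbon bonds are cut: the methyl on the C5 oxygen and an isopropyl on the C3' oxygen. C5 has to travel as a methyl ether because quinone 6 carries a methoxyl on that carbon. This costs no extra step, since BCl3 chelated between the C4 carbonyl and the C5 oxygen (bis(dichloroborate) 16) removes the peri methyl and also cleaves a secondary alkyl aryl ether. A benzyl group on ring B would bring a weak benzylic C–H into the photochemical step. A free phenol would quench the excited quinone. The precursor 15 is a robust, fully O-alkylated flavone, and the forward step must leave the methoxyls on C6, C7, C8 and C4' untouched.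

**15 from 12.** The O1–C2 bond is cut and the C2=C3 double bond is taken back to the chalcone level. Iodine in DMSO closes 2'-hydroxychalcone 12 through flavanone 13 and 3-iodoflavanone 14 and dehydrogenates in the same flask. The neighbouring cut, C2–C3 by a diketone route, would need an acetophenone and a separate aroyl unit and would forfeit the one-step assembly of the C6–C3–C6 skeleton offered below. The forward reaction needs only a free hydroxyl ortho to the enone carbonyl.

**12 from 11.** The methyl on the future C6 oxygen is removed. Chalcone 11 has two hydroxyls; the one ortho to the ketone is locked in a hydrogen bond, the other is an ordinary phenol. The forward step is a mono-methylation that must stop at the unchelated site. The precursor is no smaller, but it is the direct product of the skeletal union.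

**11 from 6 and 9.** This is the key cut, C4–C4a. The polar alternative, acylation of a pentaoxygenated phenol followed by aldol condensation, needs two steps and a Lewis acid on a fragile arene. Here quinone 6 and enal 9 are joined in one light-driven step that delivers the whole carbon skeleton with every oxygen in place, through keto tautomer 10. The quinone has a single C–H position, so the site of bond formation is not in question. The forward reaction has to favour abstraction of the formyl hydrogen over reactions of the styryl double bond. Both partners are small, achiral and three and two steps from commercial materials.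

**6 from 5, 3 and 1.** The quinone is unravelled by oxidative demethylation to 2,3,4,5-tetramethoxyphenol (5), in which the methoxyl para to the hydroxyl is the one lost. The phenol oxygen comes from aldehyde 3 by Dakin oxidation through formate 4. The aldehyde comes from 1,2,3,4-tetramethoxybenzene (1) by Vilsmeier–Haack formylation through iminium salt 2. The two open positions of 1 are equivalent, so the only aromatic C–H functionalisation of the route has no regiochemical issue.

**9 from 8 and 7.** The C=C bond of the enal is cut by a Wittig disconnection to 3-isopropoxy-4-methoxybenzaldehyde (8) and a formylmethylene ylide. Aldehyde 8 is the isopropyl ether of isovanillin (7). A stabilised ylide is asked to deliver the E enal and to stop after one homologation.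

## Roads not taken

**Alternative 1:** Ring A is grown onto a preformed ring C by cutting C8–C8a. A squarate ester is combined with a 3-metallated 6-aryl-4-pyranone to give 4-[6-(3-benzyloxy-4-methoxyphenyl)-4-oxo-4H-pyran-3-yl]-4-hydroxy-2,3-dimethoxycyclobut-2-en-1-one (A1). Heating opens A1 to a dienylketene, which closes onto the pyranone carbon next to oxygen to give the 5,8-hydroquinone A2.
- Merits: the endgame is the best of all the plans. A2 already carries the free, chelated C5 hydroxyl, and its unchelated C8 hydroxyl is simply methylated, so no demethylation is needed. The ring A oxygens are placed without ambiguity.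
- Weak points: the pyranone must first be built (several steps) and then metallated at C3, although 4-pyranones are themselves acceptors for organometallics. The electrocyclisation must engage an enol-ether double bond of the pyranone instead of the usual arene or alkene. The squarate is costly.
- Comparison: in phenol differentiation this road is superior, and the chosen plan must accept a final BCl3 step in exchange. The chosen plan offers cheap aromatic starting materials that bring all ring A oxygens with them, a shorter sequence, and no organometallic step on a sensitive heterocycle.

**Alternative 2:** Ring C is closed at C2=C3 by an intramolecular Wittig reaction on an ester carbonyl. The precursor is 2,3,4,5-tetramethoxy-6-[2-(triphenylphosphoranylidene)acetyl]phenyl 3-benzyloxy-4-methoxybenzoate (A3), and heating gives flavone A4 with loss of triphenylphosphine oxide.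
- Merits: every step is of a well-established kind, and the ring closes thermally under neutral conditions at the flavone oxidation level. No oxidant meets the electron-rich ring, and no photochemistry is needed.
- Weak points: A3 requires the ring A ortho-hydroxyacetophenone (an ionic acylation of phenol 5), then α-bromination, phosphonium salt formation, ylide generation and O-aroylation in competition with C-acylation of the ylide. This is four to five operations from phenol 5, where the chosen plan needs three (steps 3, 6 and 7) to reach its cyclisation precursor 12. A4 still carries the C5 methyl ether, so the same final deprotection remains.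
- Comparison: step for step this road is more reliable than a photochemical union. The chosen plan sets against it a route about two steps shorter and a single convergent step that forms the full skeleton.

**Alternative 3:** Ring C is closed at O1–C8a by anodic C–H/O–H coupling. The precursor 1-(3-isopropoxy-4-methoxyphenyl)-3-(2,3,4,5-tetramethoxyphenyl)propane-1,3-dione (A5) has hydrogen where O1 will be. Oxidation of ring A in hexafluoroisopropanol lets the enol oxygen attack C8a and gives flavone A6, identical with 15.
- Merits: this is the shortest road. A5 would follow by Claisen condensation from two simple aromatic building blocks, no quinone or Dakin step is needed, and the endgame is shared with the chosen plan.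
- Weak points: ring A of A5 has methoxyls in a para relationship (C5 and C8), the classical setting for oxidative demethylation to a quinone. The ring B diether and the enolised diketone are oxidised at similar potentials. The product remains oxidisable. Closure of a six-membered chromone ring by this mode is much less established than five-membered cases.
- Comparison: if the electrolysis were selective, this plan would be two to three steps shorter. In the chosen plan O1 is on C8a from the start, and selectivity rests on structure (one C–H on the quinone, one chelated hydroxyl) and not on small differences in oxidation potential.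

Key step: step 6

Remark on the chemistry: the target has no stereocentre. The sp3 centres of the transient intermediates 10, 13 and 14 form as racemates and are drawn without configuration. Formate 4 is taken to be cleaved by methanolysis.

## Route

Step 1
Reactants: 1 1,2,3,4-tetramethoxybenzene
Product: 3 2,3,4,5-tetramethoxybenzaldehyde, via iminium dichlorophosphate 2 (not isolated)
Conditions: POCl3, DMF, 0 °C to 80 °C; then H2O, 0 °C to rt
Reagents that add atoms: N,N-dimethylformamide, CN(C)C=O; water, O
Why: Vilsmeier–Haack formylation; the two free positions of 1 are equivalent and each is ortho to one methoxyl and para to another, so a single aldehyde is expected after hydrolysis of iminium salt 2.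

Step 2
Reactants: 3 2,3,4,5-tetramethoxybenzaldehyde
Product: 5 2,3,4,5-tetramethoxyphenol, via 2,3,4,5-tetramethoxyphenyl formate 4 (not isolated)
Conditions: 30% aq H2O2, H2SO4 (cat.), MeOH, rt
Reagents that add atoms: hydrogen peroxide, OO
Why: Acid-catalysed Dakin (Baeyer–Villiger-type) oxidation; the ortho and para methoxyls make aryl migration dominant, and formate 4 is methanolysed in the same flask.

Step 3
Reactants: 5 2,3,4,5-tetramethoxyphenol
Product: 6 2,3,5-trimethoxy-1,4-benzoquinone
Conditions: (NH4)2Ce(NO3)6 (2.2 equiv), MeCN/H2O, 0 °C
Reagents that add atoms: water, O
Why: Oxidative demethylation of a para-methoxyphenol by tetravalent cerium; two one-electron oxidations give a phenoxonium ion, water adds at the methoxyl-bearing para carbon and methanol is expelled, which should give the para-quinone.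

Step 4
Reactants: 7 isovanillin (3-hydroxy-4-methoxybenzaldehyde)
Product: 8 3-isopropoxy-4-methoxybenzaldehyde
Conditions: 2-bromopropane, K2CO3, DMF, 70 °C
Reagents that add atoms: 2-bromopropane, CC(C)Br
Why: Williamson ether synthesis on the only acidic group; the isopropyl ether has no phenolic hydrogen to quench the excited quinone in step 6 and falls to BCl3 in step 9.

Step 5
Reactants: 8 3-isopropoxy-4-methoxybenzaldehyde
Product: 9 (E)-3-(3-isopropoxy-4-methoxyphenyl)prop-2-enal
Conditions: Ph3P=CHCHO (1.2 equiv), toluene, 110 °C
Reagents that add atoms: (triphenylphosphoranylidene)acetaldehyde, O=CC=P(c1ccccc1)(c1ccccc1)c1ccccc1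
Why: Wittig olefination with a stabilised ylide, which should give the E enal; the product is a vinylogous, donor-substituted aldehyde and is less electrophilic than 8, which disfavours a second homologation.

Step 6
Reactants: 6 2,3,5-trimethoxy-1,4-benzoquinone; 9 (E)-3-(3-isopropoxy-4-methoxyphenyl)prop-2-enal
Product: 11 (E)-1-(2,5-dihydroxy-3,4,6-trimethoxyphenyl)-3-(3-isopropoxy-4-methoxyphenyl)prop-2-en-1-one, via keto tautomer 10 (not isolated)
Conditions: hν (blue LEDs, 450 nm), degassed benzene, 20 °C, argon
Reagents that add atoms: none
Why: This is a photochemical Friedel–Crafts-type acylation of a 1,4-quinone by an aldehyde, a reaction known for benzo- and naphthoquinones with aliphatic, aromatic and conjugated aldehydes and applied here to a trimethoxyquinone and an electron-rich cinnamaldehyde; it is an addition of one molecule of 9 to one molecule of 6 in which every atom of both partners ends up in 11. Blue light is absorbed only by 6 (n–π* band), and its triplet should abstract the formyl hydrogen of 9 to give a semiquinone and a cinnamoyl radical. The nucleophilic acyl radical bonds to the one unsubstituted ring carbon, either directly in the radical pair, by addition to ground-state 6 followed by hydrogen return, or by O-acylation and photo-Fries shift to the only free ortho position; this forms the C4–C4a bond in keto tautomer 10, which enolises to hydroquinone 11. No ring is closed and no stereocentre is created; the E geometry should be retained, and any Z isomer would be harmless because step 8 places this double bond in ring C. The step needs site selectivity, which the substrate secures because every other quinone carbon carries a methoxyl. It also needs chemoselectivity for the formyl C–H over the styryl double bond and the ether C–H bonds, which rests on the formyl hydrogen being the weakest and polarity-matched to the electrophilic n–π* oxygen and on the enal staying unexcited at 450 nm. The conjugated acyl radical should not lose CO, since that would give a vinyl radical. Product 11 should accumulate because its acyl group makes the corresponding quinone a stronger oxidant than 6, so redox exchange with unreacted 6 lies on the side of 11.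

Step 7
Reactants: 11 (E)-1-(2,5-dihydroxy-3,4,6-trimethoxyphenyl)-3-(3-isopropoxy-4-methoxyphenyl)prop-2-en-1-one
Product: 12 (E)-1-(2-hydroxy-3,4,5,6-tetramethoxyphenyl)-3-(3-isopropoxy-4-methoxyphenyl)prop-2-en-1-one
Conditions: MeI (1.1 equiv), K2CO3, degassed acetone, rt, argon
Reagents that add atoms: iodomethane, CI
Why: Chelation-controlled O-methylation; the hydroxyl ortho to the ketone is held in a hydrogen bond and is the poorer nucleophile, so one equivalent of MeI should alkylate only the free hydroxyl, as with 2,5-dihydroxyaryl ketones in general.

Step 8
Reactants: 12 (E)-1-(2-hydroxy-3,4,5,6-tetramethoxyphenyl)-3-(3-isopropoxy-4-methoxyphenyl)prop-2-en-1-one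
Product: 15 2-(3-isopropoxy-4-methoxyphenyl)-5,6,7,8-tetramethoxy-4H-chromen-4-one, via flavanone 13 (not isolated), via 3-iodoflavanone 14 (not isolated)
Conditions: I2 (10 mol%), DMSO, 120 °C
Reagents that add atoms: none
Why: Iodine/DMSO oxidative cyclisation of a 2'-hydroxychalcone; 6-endo oxa-Michael addition of the chelated hydroxyl gives flavanone 13, iodination of its enol gives 14, and loss of HI gives the flavone while DMSO reoxidises HI to I2. The same conditions are standard for 2'-hydroxy-3',4',5',6'-tetramethoxychalcones.

Step 9
Reactants: 15 2-(3-isopropoxy-4-methoxyphenyl)-5,6,7,8-tetramethoxy-4H-chromen-4-one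
Product: 17 gardenin D, via bis(dichloroborate) 16 (not isolated)
Conditions: BCl3 (3 equiv), CH2Cl2, −78 °C to 0 °C; then H2O
Reagents that add atoms: none
Why: Lewis-acid ether cleavage; BCl3 chelated between the C4 carbonyl and the C5 oxygen should remove only the peri methyl, and it cleaves isopropyl aryl ethers in the presence of methyl ethers, so both phenols are released on hydrolysis of 16.

## Compound list

1 | 1,2,3,4-tetramethoxybenzene | COc1ccc(OC)c(OC)c1OC | starting material
2 | N,N-dimethyl-(2,3,4,5-tetramethoxyphenyl)methaniminium dichlorophosphate | COc1cc(C=[N+](C)C)c(OC)c(OC)c1OC.[O-]P(=O)(Cl)Cl | intermediate (not isolated)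
3 | 2,3,4,5-tetramethoxybenzaldehyde | COc1cc(C=O)c(OC)c(OC)c1OC | intermediate
4 | 2,3,4,5-tetramethoxyphenyl formate | COc1cc(OC=O)c(OC)c(OC)c1OC | intermediate (not isolated)
5 | 2,3,4,5-tetramethoxyphenol | COc1cc(O)c(OC)c(OC)c1OC | intermediate
6 | 2,3,5-trimethoxy-1,4-benzoquinone | COC1=CC(=O)C(OC)=C(OC)C1=O | intermediate
7 | isovanillin (3-hydroxy-4-methoxybenzaldehyde) | COc1ccc(C=O)cc1O | starting material
8 | 3-isopropoxy-4-methoxybenzaldehyde | COc1ccc(C=O)cc1OC(C)C | intermediate
9 | (E)-3-(3-isopropoxy-4-methoxyphenyl)prop-2-enal | COc1ccc(/C=C/C=O)cc1OC(C)C | intermediate
10 | 4-hydroxy-6-[(E)-3-(3-isopropoxy-4-methoxyphenyl)prop-2-enoyl]-2,3,5-trimethoxycyclohexa-2,4-dien-1-one (racemic keto tautomer of 11) | COc1ccc(/C=C/C(=O)C2C(=O)C(OC)=C(OC)C(O)=C2OC)cc1OC(C)C | intermediate (not isolated)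
11 | (E)-1-(2,5-dihydroxy-3,4,6-trimethoxyphenyl)-3-(3-isopropoxy-4-methoxyphenyl)prop-2-en-1-one | COc1ccc(/C=C/C(=O)c2c(O)c(OC)c(OC)c(O)c2OC)cc1OC(C)C | intermediate
12 | (E)-1-(2-hydroxy-3,4,5,6-tetramethoxyphenyl)-3-(3-isopropoxy-4-methoxyphenyl)prop-2-en-1-one | COc1ccc(/C=C/C(=O)c2c(O)c(OC)c(OC)c(OC)c2OC)cc1OC(C)C | intermediate
13 | 2-(3-isopropoxy-4-methoxyphenyl)-5,6,7,8-tetramethoxychroman-4-one (racemic) | COc1ccc(C2CC(=O)c3c(OC)c(OC)c(OC)c(OC)c3O2)cc1OC(C)C | intermediate (not isolated)
14 | 3-iodo-2-(3-isopropoxy-4-methoxyphenyl)-5,6,7,8-tetramethoxychroman-4-one (racemic, relative configuration of no consequence) | COc1ccc(C2Oc3c(OC)c(OC)c(OC)c(OC)c3C(=O)C2I)cc1OC(C)C | intermediate (not isolated)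
15 | 2-(3-isopropoxy-4-methoxyphenyl)-5,6,7,8-tetramethoxy-4H-chromen-4-one | COc1ccc(-c2cc(=O)c3c(OC)c(OC)c(OC)c(OC)c3o2)cc1OC(C)C | intermediate
16 | 5-(dichloroboryloxy)-2-[3-(dichloroboryloxy)-4-methoxyphenyl]-6,7,8-trimethoxy-4H-chromen-4-one | COc1ccc(-c2cc(=O)c3c(OB(Cl)Cl)c(OC)c(OC)c(OC)c3o2)cc1OB(Cl)Cl | intermediate (not isolated)
17 | gardenin D, 5-hydroxy-2-(3-hydroxy-4-methoxyphenyl)-6,7,8-trimethoxy-4H-chromen-4-one | COc1ccc(-c2cc(=O)c3c(O)c(OC)c(OC)c(OC)c3o2)cc1O | target

## Step count and risk assessment

Total: 9 steps. Longest linear sequence: 7 steps (steps 1, 2, 3, 6, 7, 8, 9 from compound 1); the ring B branch contributes steps 4 and 5.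

**Step 6 (key step).** The excited quinone may be quenched without bond formation by electron transfer from the electron-rich dialkoxystyryl unit of 9. Cycloaddition of the quinone carbonyl to the styryl double bond, O-acylation without migration to carbon, and hydrogen abstraction from the isopropoxy methine may also divert material. Three methoxyls may further make the triplet of 6 a sluggish hydrogen abstractor.
- Fallback: the C4–C4a bond is made by polar chemistry. Phenol 5 is acylated ortho to the hydroxyl with acetic acid and BF3·OEt2 to give 1-(2-hydroxy-3,4,5,6-tetramethoxyphenyl)ethan-1-one F1. Claisen–Schmidt condensation of F1 with aldehyde 8 (KOH, EtOH) then rejoins the route at chalcone 12.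

**Step 7.** Selectivity may erode through alkylation of the chelated hydroxyl, and the electron-rich hydroquinone monoanion may be oxidised by traces of air. Base-induced ring closure to the flavanone would be harmless, since step 8 passes through 13.
- Fallback: the two hydroxyls are told apart by ring formation instead of by chelation. From 11, NaOAc in refluxing ethanol under argon closes the chelated hydroxyl onto the enone to give 6-hydroxy-2-(3-isopropoxy-4-methoxyphenyl)-5,7,8-trimethoxychroman-4-one F2. Its single remaining hydroxyl is methylated with TMSCHN2 and i-Pr2NEt in MeOH/MeCN, which returns to the route at flavanone 13, and 13 is then taken through the iodine/DMSO conditions of step 8.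

**Step 9.** Dealkylation may overrun to the C6 methyl (relayed by the boron chelate at C5) or to the C4' methyl next to the ring B borate, or the isopropyl cleavage may stay incomplete at the temperature that protects the methyl ethers.
- Fallback: the two unmaskings are separated. From 15, concentrated HCl in refluxing ethanol hydrolyses only the peri methoxyl, a Brønsted-acid hydrolysis that is driven by the protonated C4 carbonyl and is therefore confined to C5, to give 5-hydroxy-2-(3-isopropoxy-4-methoxyphenyl)-6,7,8-trimethoxy-4H-chromen-4-one F3. The isopropyl ether of F3 is then cleaved with a small excess of BCl3 at −78 °C to arrive at 17.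

**Step 5.** The ylide may homologate the product a second time to the dienal, and conversion of the electron-rich aldehyde may be slow.
- Fallback: from 8, Horner–Wadsworth–Emmons reaction with triethyl phosphonoacetate (NaH, THF) gives ethyl (E)-3-(3-isopropoxy-4-methoxyphenyl)prop-2-enoate F4. Reduction with i-Bu2AlH (CH2Cl2, −78 °C) gives (E)-3-(3-isopropoxy-4-methoxyphenyl)prop-2-en-1-ol F5, and oxidation with MnO2 in CH2Cl2 returns to 9.

**Step 3.** Oxidation may partly take the ortho course (loss of the methyl next to the hydroxyl), the vinylogous-ester methoxyls of 6 may be hydrolysed in the acidic aqueous medium, and the ring may be nitrated.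
- Fallback: from 5, PhI(OAc)2 in methanol at 0 °C traps the phenoxonium ion at the para carbon as the quinone monoketal 2,3,4,4,5-pentamethoxycyclohexa-2,5-dien-1-one F6. Hydrolysis of F6 with dilute aqueous acetic acid returns to 6.

## Further compounds

F1 | step 6 | 1-(2-hydroxy-3,4,5,6-tetramethoxyphenyl)ethan-1-one | CC(=O)c1c(O)c(OC)c(OC)c(OC)c1OC
F2 | step 7 | 6-hydroxy-2-(3-isopropoxy-4-methoxyphenyl)-5,7,8-trimethoxychroman-4-one (racemic) | COc1ccc(C2CC(=O)c3c(OC)c(O)c(OC)c(OC)c3O2)cc1OC(C)C
F3 | step 9 | 5-hydroxy-2-(3-isopropoxy-4-methoxyphenyl)-6,7,8-trimethoxy-4H-chromen-4-one | COc1ccc(-c2cc(=O)c3c(O)c(OC)c(OC)c(OC)c3o2)cc1OC(C)C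
F4 | step 5 | ethyl (E)-3-(3-isopropoxy-4-methoxyphenyl)prop-2-enoate | CCOC(=O)/C=C/c1ccc(OC)c(OC(C)C)c1
F5 | step 5 | (E)-3-(3-isopropoxy-4-methoxyphenyl)prop-2-en-1-ol | COc1ccc(/C=C/CO)cc1OC(C)C
F6 | step 3 | 2,3,4,4,5-pentamethoxycyclohexa-2,5-dien-1-one | COC1=CC(=O)C(OC)=C(OC)C1(OC)OC
A1 | alternative 1 | 4-[6-(3-benzyloxy-4-methoxyphenyl)-4-oxo-4H-pyran-3-yl]-4-hydroxy-2,3-dimethoxycyclobut-2-en-1-one (racemic) | COC1=C(OC)C(O)(c2coc(-c3ccc(OC)c(OCc4ccccc4)c3)cc2=O)C1=O
A2 | alternative 1 | 2-(3-benzyloxy-4-methoxyphenyl)-5,8-dihydroxy-6,7-dimethoxy-4H-chromen-4-one | COc1ccc(-c2cc(=O)c3c(O)c(OC)c(OC)c(O)c3o2)cc1OCc1ccccc1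
A3 | alternative 2 | 2,3,4,5-tetramethoxy-6-[2-(triphenylphosphoranylidene)acetyl]phenyl 3-benzyloxy-4-methoxybenzoate | COc1ccc(C(=O)Oc2c(OC)c(OC)c(OC)c(OC)c2C(=O)C=P(c2ccccc2)(c2ccccc2)c2ccccc2)cc1OCc1ccccc1
A4 | alternative 2 | 2-(3-benzyloxy-4-methoxyphenyl)-5,6,7,8-tetramethoxy-4H-chromen-4-one | COc1ccc(-c2cc(=O)c3c(OC)c(OC)c(OC)c(OC)c3o2)cc1OCc1ccccc1
A5 | alternative 3 | 1-(3-isopropoxy-4-methoxyphenyl)-3-(2,3,4,5-tetramethoxyphenyl)propane-1,3-dione | COc1ccc(C(=O)CC(=O)c2cc(OC)c(OC)c(OC)c2OC)cc1OC(C)C
A6 | alternative 3 | 2-(3-isopropoxy-4-methoxyphenyl)-5,6,7,8-tetramethoxy-4H-chromen-4-one | COc1ccc(-c2cc(=O)c3c(OC)c(OC)c(OC)c(OC)c3o2)cc1OC(C)C
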